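## Analysis of the target

Compound 18 is built from two (2S)-5,7-dihydroxyflavanone units joined by a diaryl ether. The oxygen on C4' of ring B of unit 1 is bonded to C6 of ring A of unit 2, and unit 2 keeps its own 4'-hydroxyl. The only stereocentres are the two C2 atoms, both S. Ring B of unit 1 and the ether oxygen lie between them, so neither can direct the other and each needs its own external control. Each C2 is a benzylic aryl ether β to the C4 ketone, so base (E1cB opening of ring C to the 2'-hydroxychalcone) or strong acid racemises it. The five phenols and the two phloroglucinol-type rings are prone to oxidation. The hard points are the ether oxygen on C6 of unit 2, which is flanked by the C5 and C7 oxygens and is not a native position of a phloroglucinol, and the need to build two nearly identical flavanones in sequence without exposing the first ring C to base. The strategy rests on ring A of unit 1: C4a is the ortho carbon of a phloroglucinol aryl ether and the most nucleophilic arene carbon of the molecule, and C4 is reached from O1 through C2 and C3. If C3 and C4 arrive as a terminal alkyne on C2, the alkyne terminus folds onto C4a; the two ortho carbons of the 3,5-dioxygenated ring are equivalent, so ring C can close in only one way.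

## Retrosynthetic reasoning

**18 from 17.** The five phenols are masked as benzyl ethers and released together in a neutral last step. Benzyl is chosen over acetal-type groups because it survives the hot acid needed in the persulfate step that leads to 4, and because the phenol 13 and the boronic acid 9 can then be bought already protected.

**17 from 16 and 15.** The C4 carbonyl of unit 1 is taken back to the alcohol 16 and then to the C3=C4 double bond of the 2H-chromene 15. This removes the β-aryloxy ketone from the ring-forming stage, so C2 of unit 1 cannot be lost by retro-oxa-Michael opening while ring C is made. Forward, the electron-rich ring A directs a Markovnikov hydration to benzylic C4, and a mild oxidation follows.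

**15 from 14.** The C4–C4a bond is cut. It joins the best arene nucleophile to a carbon that can be an alkyne terminus, and the other ring C bonds (O1–C2, C2–C3, C3–C4) are already present in the aryl propargyl ether 14. The closure is an isomerisation that adds no atoms and does not touch the four bonds of C2.

**14 from 12 and 13.** The O1–C2 bond of unit 1 is cut. Forward, an enantioselective propargylic substitution of the acetate 12 by the phenol 13 sets C2 of unit 1 as a plain ether and brings in all of ring A.

**12 from 10.** The C2–C3 bond of unit 1 is cut between carbinol and alkyne, leading to the aldehyde 10. The carbinol configuration is irrelevant because the next step erases it.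

**10 from 8 and 9.** The C2–C1' bond of unit 2 is cut. Forward, an asymmetric conjugate arylation of the chromone 8 with 9 sets C2 of unit 2 without base. A chalcone cyclisation was not used: it needs base and would involve the formyl group.

**8 from 6.** Ring C of unit 2 is opened at O1–C2 and C2–C3. Forward, a one-carbon unit is inserted between the acetyl methyl group and the ortho hydroxyl of 6 by way of the enaminone 7.

**6 from 4 and 5.** The diaryl ether is cut on the ring B side, since ring A of unit 2 is electron-rich and can only be the nucleophile. In 5 the formyl group activates the fluoride for substitution and later becomes C2 of unit 1.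

**4 from 2 and 1.** The C6 oxygen of unit 2 is removed. Forward, the phenol 2, made by selective dibenzylation of 1, is hydroxylated para to its free hydroxyl through the aryl sulfate 3.

## Alternatives that were turned down

**Alternative 1:** Ring A of unit 2 is disconnected at C7–C8 and C4a–C8a into the cyclobutenone A2 and the siloxyalkyne A3. On heating, A2 opens to a vinylketene, which adds A3; a second ring opening and a six-electron electrocyclisation give the hexasubstituted phenol A1.
- For: the aryloxy group is placed on C6 without ambiguity, and all four ring A oxygens emerge differentiated. On this regiochemical point it is stronger than the chosen route, which relies on a para-selective persulfate oxidation and on discrimination between two phenols.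
- Against: the ring it builds is an arene that phloroacetophenone already supplies. A2 is itself a multi-step, sensitive compound. A1 contains no stereocentre of the target. Still to come are removal of the C8 silyl group, cleavage of an ethyl ether, both heterocycles, both C2 centres, and conversion of the aryl bromide into all of unit 1.
- Comparison: the chosen route accepts a classical oxidation to reach the same oxygenation pattern in two steps and spends its ring-forming step on ring C of unit 1, next to a stereocentre, in far fewer steps overall.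

**Alternative 2:** Ring A of unit 2 is disconnected at C4a–C5. Thermolysis of the dioxinone A5 expels acetone; the resulting α-aryloxy acylketene is attacked by C5 of the tethered dihydropyranone, and enolisation aromatises the new ring to the flavanone A4.
- For: the diaryl ether oxygen is carried in from the start, so no hindered substitution and no ring oxidation are needed. Unit 2 appears directly with free C5 and C7 hydroxyls and its C2 already set. On these points it equals or beats the chosen route.
- Against: the nucleophile is the weakly nucleophilic α-carbon of a vinylogous ester, and it must outrun dimerisation or O-trapping of the acylketene at about 110 °C. The methylene link between the two heterocycles in A5 is not trivial to assemble. A4 then needs its phenols protected and its bromide turned into an aldehyde before unit 1 can be started, which still requires a second asymmetric flavanone synthesis.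
- Comparison: the chosen route delivers ring B of unit 1 already as an aldehyde from the substitution step and uses a ring closure with direct precedent on aryl propargyl ethers.

**Alternative 3:** Ring C of unit 2 is disconnected at C2–C3. A confined chiral imidodiphosphorimidate acid ionises the mixed methyl aryl acetal in A7 to an oxocarbenium ion spanning O1 and C2; the enol silane terminus adds to it, closing ring C and setting C2 of the tribenzyl flavanone A6.
- For: ring closure and stereocentre come from one catalytic step on a substrate derived from the same acetophenone as 4, with no chromone stage. In concept this is more direct for unit 2 than steps 4 and 5.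
- Against: the acetal can ionise in two ways, and the aryloxide, stabilised by the ortho enol silane, is the better leaving group. The wrong cation (loss of the phenol) is therefore likely, leading to acyclic products and chalcone. A7 combines two acid-labile groups and is awkward to prepare and store. A6 ends as an aryl bromide that must be formylated in the presence of the flavanone before unit 1 can be built.
- Comparison: the chosen route uses two asymmetric steps that each have precedent on their substrate class and leaves the main uncertainty in one late isomerisation.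

Key step: step 8

Assumption: (R)-t-BuPyOx in step 5 and (R,R)-Ph-pybox in step 7 are written as the ligand antipodes expected to give the (S) centres; if either induces the opposite sense on these substrates, its mirror-image ligand is used and nothing else changes.

## Route

Step 1
Reactants: 1 2,4,6-trihydroxyacetophenone
Product: 2 1-[2,4-bis(benzyloxy)-6-hydroxyphenyl]ethan-1-one
Conditions: BnBr (2.1 equiv), K2CO3, DMF, 0 °C to rt
Reagents that add atoms: benzyl bromide, BrCc1ccccc1
Why: Williamson etherification; the hydroxyl hydrogen-bonded to the acetyl group is the least nucleophilic and stays free, as needed later for ring C of unit 2.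

Step 2
Reactants: 2 1-[2,4-bis(benzyloxy)-6-hydroxyphenyl]ethan-1-one
Product: 4 1-[2,4-bis(benzyloxy)-3,6-dihydroxyphenyl]ethan-1-one, via aryl potassium sulfate 3 (not isolated)
Conditions: K2S2O8, aq NaOH, pyridine, 10–20 °C; then HCl (pH 1), Na2SO3, 90 °C
Reagents that add atoms: potassium peroxodisulfate, [K+].[K+].[O-]S(=O)(=O)OOS(=O)(=O)[O-]
Why: Elbs persulfate oxidation: the phenoxide of 2 is attacked by peroxodisulfate at its free para carbon (the future C6 of unit 2) and the aryl sulfate 3 is then hydrolysed by acid. Benzyl ethers survive both stages, which acetal-type protecting groups would not.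

Step 3
Reactants: 4 1-[2,4-bis(benzyloxy)-3,6-dihydroxyphenyl]ethan-1-one; 5 4-fluorobenzaldehyde
Product: 6 4-[3-acetyl-2,6-bis(benzyloxy)-4-hydroxyphenoxy]benzaldehyde
Conditions: 5 (1.0 equiv), K2CO3, degassed DMF, Ar, 70–80 °C
Reagents that add atoms: none
Why: Nucleophilic aromatic substitution (SNAr) activated by the para formyl group; the phenoxide between the two benzyloxy groups is the more nucleophilic oxygen, since the chelated one is delocalised into the acetyl group, as in O-alkylations of such 2,5-dihydroxyacetophenones. One equivalent of 5 and exclusion of oxygen limit double arylation and quinone formation.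

Step 4
Reactants: 6 4-[3-acetyl-2,6-bis(benzyloxy)-4-hydroxyphenoxy]benzaldehyde
Product: 8 4-{[5,7-bis(benzyloxy)-4-oxo-4H-chromen-6-yl]oxy}benzaldehyde, via enaminone 7 (not isolated)
Conditions: Me2NCH(OMe)2, toluene, 90 °C; then conc. HCl, CH2Cl2, rt
Reagents that add atoms: N,N-dimethylformamide dimethyl acetal, COC(OC)N(C)C
Why: Enaminone route to chromones: condensation at the acetyl methyl group, then acid-induced addition of the ortho hydroxyl and loss of dimethylamine. The formyl group has no enolisable hydrogen and does not react with the formamide acetal.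

Step 5
Reactants: 8 4-{[5,7-bis(benzyloxy)-4-oxo-4H-chromen-6-yl]oxy}benzaldehyde; 9 4-(benzyloxy)phenylboronic acid
Product: 10 4-{[(2S)-5,7-bis(benzyloxy)-2-[4-(benzyloxy)phenyl]-4-oxochroman-6-yl]oxy}benzaldehyde
Conditions: Pd(OCOCF3)2 (10 mol %), (R)-t-BuPyOx (12 mol %), NH4PF6, H2O, 9 (2 equiv), ClCH2CH2Cl, 60 °C
Reagents that add atoms: none
Why: Asymmetric conjugate addition of an arylboronic acid to a chromone under divalent palladium: transmetalation gives an aryl–palladium cation, C2=C3 inserts on the face left open by the tert-butyl group of the pyridine–oxazoline ligand (this sets C2 of unit 2 as S), and water protonates the palladium enolate. Cationic palladium of this type adds to enones much faster than to aldehydes, and no base is present, so ring C does not open.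

Step 6
Reactants: 10 4-{[(2S)-5,7-bis(benzyloxy)-2-[4-(benzyloxy)phenyl]-4-oxochroman-6-yl]oxy}benzaldehyde
Product: 12 1-(4-{[(2S)-5,7-bis(benzyloxy)-2-[4-(benzyloxy)phenyl]-4-oxochroman-6-yl]oxy}phenyl)prop-2-yn-1-yl acetate (both epimers at the carbinol carbon), via bromomagnesium alkoxide 11 (not isolated)
Conditions: HC≡CMgBr (1.2 equiv), THF, −78 to −40 °C; then Ac2O, −40 to 0 °C
Reagents that add atoms: ethynylmagnesium bromide, C#C[Mg]Br; acetic anhydride, CC(=O)OC(C)=O
Why: Grignard addition to the aldehyde, which is far more electrophilic than the hindered C4 ketone of unit 2 with its three donor oxygens, followed by O-acetylation of the alkoxide in the same flask. The new carbinol centre is left uncontrolled because step 7 erases it.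

Step 7
Reactants: 12 1-(4-{[(2S)-5,7-bis(benzyloxy)-2-[4-(benzyloxy)phenyl]-4-oxochroman-6-yl]oxy}phenyl)prop-2-yn-1-yl acetate; 13 3,5-bis(benzyloxy)phenol
Product: 14 (2S)-5,7-bis(benzyloxy)-2-[4-(benzyloxy)phenyl]-6-(4-{(1S)-1-[3,5-bis(benzyloxy)phenoxy]prop-2-yn-1-yl}phenoxy)chroman-4-one
Conditions: CuOTf·1/2C6H6 (5 mol %), (R,R)-Ph-pybox (10 mol %), iPr2NEt, CH2Cl2, −20 °C
Reagents that add atoms: none
Why: Copper-catalysed asymmetric propargylic etherification: monovalent copper forms the acetylide, acetate leaves to give a copper allenylidene in which the carbinol centre of both epimers of 12 is erased, and the phenol oxygen adds to the γ-carbon on the face left open by the pybox phenyl groups, setting C2 of unit 1 as S. The aprotic medium favours attack through oxygen over ring carbon.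

Step 8
Reactants: 14 (2S)-5,7-bis(benzyloxy)-2-[4-(benzyloxy)phenyl]-6-(4-{(1S)-1-[3,5-bis(benzyloxy)phenoxy]prop-2-yn-1-yl}phenoxy)chroman-4-one
Product: 15 (2S)-5,7-bis(benzyloxy)-2-[4-(benzyloxy)phenyl]-6-{4-[(2S)-5,7-bis(benzyloxy)-2H-chromen-2-yl]phenoxy}chroman-4-one
Conditions: Ph3PAuNTf2 (3 mol %), CH2Cl2, 4 Å MS, 0 °C to rt; Et3N quench
Reagents that add atoms: none
Why: Cationic monovalent gold binds the terminal alkyne of 14, and the ortho carbon of the 3,5-bis(benzyloxy)phenyl ether attacks the terminal alkyne carbon anti to the metal in a Friedel–Crafts sense, forming C4–C4a; loss of the ring proton restores the arene and protodeauration of the C3 vinylgold species releases the catalyst. The closest known reaction type is the gold- or platinum-catalysed intramolecular hydroarylation of aryl propargyl ethers to 2H-chromenes. Ring C of unit 1 closes in the 6-endo-dig mode. No stereocentre is created: C2, set in step 7, keeps all four bonds and stays S. Endo closure is needed over 5-exo closure; the unhindered alkyne terminus, the propargylic oxygen (which disfavours positive charge on the internal carbon) and the three-atom tether all favour it. A single regioisomer is needed; the two ortho carbons are equivalent, and ring B and the rings of unit 2 are too remote to compete. The benzylic, propargylic C2–O bond must not ionise, so a neutral aprotic catalyst, a cold dilute solution, molecular sieves and a basic quench are used. The high nucleophilicity of ring A should keep the cyclisation fast under these mild conditions.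

Step 9
Reactants: 15 (2S)-5,7-bis(benzyloxy)-2-[4-(benzyloxy)phenyl]-6-{4-[(2S)-5,7-bis(benzyloxy)-2H-chromen-2-yl]phenoxy}chroman-4-one
Product: 16 (2S)-5,7-bis(benzyloxy)-2-[4-(benzyloxy)phenyl]-6-{4-[(2S,4RS)-5,7-bis(benzyloxy)-4-hydroxychroman-2-yl]phenoxy}chroman-4-one
Conditions: Co(acac)2 (20 mol %), PhSiH3, O2 (1 atm), THF, 0 °C to rt
Reagents that add atoms: dioxygen, O=O
Why: Mukaiyama hydration: a cobalt hydride (from divalent cobalt, silane and oxygen) transfers a hydrogen atom to C3, the C4 benzylic radical stabilised by ring A traps O2, and the silane reduces the peroxide to the alcohol. Both C4 epimers are acceptable, and any ketone formed directly is the product of step 10; C2 is not part of the radical and keeps its configuration.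

Step 10
Reactants: 16 (2S)-5,7-bis(benzyloxy)-2-[4-(benzyloxy)phenyl]-6-{4-[(2S,4RS)-5,7-bis(benzyloxy)-4-hydroxychroman-2-yl]phenoxy}chroman-4-one
Product: 17 (2S)-5,7-bis(benzyloxy)-2-[4-(benzyloxy)phenyl]-6-{4-[(2S)-5,7-bis(benzyloxy)-4-oxochroman-2-yl]phenoxy}chroman-4-one
Conditions: Dess–Martin periodinane, pyridine, CH2Cl2, 0 °C to rt
Reagents that add atoms: none
Why: Dess–Martin oxidation of a secondary benzylic alcohol; the pyridine buffer prevents acid ionisation of the electron-rich flavan-4-ol and leaves both C2 centres untouched.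

Step 11
Reactants: 17 (2S)-5,7-bis(benzyloxy)-2-[4-(benzyloxy)phenyl]-6-{4-[(2S)-5,7-bis(benzyloxy)-4-oxochroman-2-yl]phenoxy}chroman-4-one
Product: 18 (2S)-6-{4-[(2S)-5,7-dihydroxy-4-oxochroman-2-yl]phenoxy}-5,7-dihydroxy-2-(4-hydroxyphenyl)chroman-4-one
Conditions: H2 (1 atm), Pd/C (10 %), EtOAc/MeOH, rt
Reagents that add atoms: none
Why: Hydrogenolysis of five benzyl aryl ethers on zerovalent palladium under neutral conditions, so neither flavanone can racemise. The cyclic benzylic C2–O bonds and the chelated ketones of flavanones are much slower to reduce than O-benzyl groups at room temperature and atmospheric pressure.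

## Compound list

1 | 2,4,6-trihydroxyacetophenone | CC(=O)c1c(O)cc(O)cc1O | starting material
2 | 1-[2,4-bis(benzyloxy)-6-hydroxyphenyl]ethan-1-one | CC(=O)c1c(O)cc(OCc2ccccc2)cc1OCc1ccccc1 | intermediate
3 | potassium 3-acetyl-2,6-bis(benzyloxy)-4-hydroxyphenyl sulfate | CC(=O)c1c(O)cc(OCc2ccccc2)c(OS(=O)(=O)[O-])c1OCc1ccccc1.[K+] | intermediate (not isolated)
4 | 1-[2,4-bis(benzyloxy)-3,6-dihydroxyphenyl]ethan-1-one | CC(=O)c1c(O)cc(OCc2ccccc2)c(O)c1OCc1ccccc1 | intermediate
5 | 4-fluorobenzaldehyde | O=Cc1ccc(F)cc1 | starting material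
6 | 4-[3-acetyl-2,6-bis(benzyloxy)-4-hydroxyphenoxy]benzaldehyde | CC(=O)c1c(O)cc(OCc2ccccc2)c(Oc2ccc(C=O)cc2)c1OCc1ccccc1 | intermediate
7 | 4-{2,6-bis(benzyloxy)-3-[(2E)-3-(dimethylamino)prop-2-enoyl]-4-hydroxyphenoxy}benzaldehyde | CN(C)/C=C/C(=O)c1c(O)cc(OCc2ccccc2)c(Oc2ccc(C=O)cc2)c1OCc1ccccc1 | intermediate (not isolated)
8 | 4-{[5,7-bis(benzyloxy)-4-oxo-4H-chromen-6-yl]oxy}benzaldehyde | O=Cc1ccc(Oc2c(OCc3ccccc3)cc3occc(=O)c3c2OCc2ccccc2)cc1 | intermediate
9 | 4-(benzyloxy)phenylboronic acid | OB(O)c1ccc(OCc2ccccc2)cc1 | starting material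
10 | 4-{[(2S)-5,7-bis(benzyloxy)-2-[4-(benzyloxy)phenyl]-4-oxochroman-6-yl]oxy}benzaldehyde | O=Cc1ccc(Oc2c(OCc3ccccc3)cc3c(c2OCc2ccccc2)C(=O)C[C@@H](c2ccc(OCc4ccccc4)cc2)O3)cc1 | intermediate
11 | bromomagnesium 1-(4-{[(2S)-5,7-bis(benzyloxy)-2-[4-(benzyloxy)phenyl]-4-oxochroman-6-yl]oxy}phenyl)prop-2-yn-1-olate, both epimers | C#CC(O[Mg]Br)c1ccc(Oc2c(OCc3ccccc3)cc3c(c2OCc2ccccc2)C(=O)C[C@@H](c2ccc(OCc4ccccc4)cc2)O3)cc1 | intermediate (not isolated)
12 | 1-(4-{[(2S)-5,7-bis(benzyloxy)-2-[4-(benzyloxy)phenyl]-4-oxochroman-6-yl]oxy}phenyl)prop-2-yn-1-yl acetate, both epimers at the carbinol carbon | C#CC(OC(C)=O)c1ccc(Oc2c(OCc3ccccc3)cc3c(c2OCc2ccccc2)C(=O)C[C@@H](c2ccc(OCc4ccccc4)cc2)O3)cc1 | intermediate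
13 | 3,5-bis(benzyloxy)phenol | Oc1cc(OCc2ccccc2)cc(OCc2ccccc2)c1 | starting material
14 | (2S)-5,7-bis(benzyloxy)-2-[4-(benzyloxy)phenyl]-6-(4-{(1S)-1-[3,5-bis(benzyloxy)phenoxy]prop-2-yn-1-yl}phenoxy)chroman-4-one | C#C[C@@H](c1ccc(Oc2c(OCc3ccccc3)cc3c(c2OCc2ccccc2)C(=O)C[C@@H](c2ccc(OCc4ccccc4)cc2)O3)cc1)Oc1cc(OCc2ccccc2)cc(OCc2ccccc2)c1 | intermediate
15 | (2S)-5,7-bis(benzyloxy)-2-[4-(benzyloxy)phenyl]-6-{4-[(2S)-5,7-bis(benzyloxy)-2H-chromen-2-yl]phenoxy}chroman-4-one | C1=C[C@@H](c2ccc(Oc3c(OCc4ccccc4)cc4c(c3OCc3ccccc3)C(=O)C[C@@H](c3ccc(OCc5ccccc5)cc3)O4)cc2)Oc2cc(OCc3ccccc3)cc(OCc3ccccc3)c21 | intermediate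
16 | (2S)-5,7-bis(benzyloxy)-2-[4-(benzyloxy)phenyl]-6-{4-[(2S,4RS)-5,7-bis(benzyloxy)-4-hydroxychroman-2-yl]phenoxy}chroman-4-one | OC1C[C@@H](c2ccc(Oc3c(OCc4ccccc4)cc4c(c3OCc3ccccc3)C(=O)C[C@@H](c3ccc(OCc5ccccc5)cc3)O4)cc2)Oc2cc(OCc3ccccc3)cc(OCc3ccccc3)c21 | intermediate
17 | (2S)-5,7-bis(benzyloxy)-2-[4-(benzyloxy)phenyl]-6-{4-[(2S)-5,7-bis(benzyloxy)-4-oxochroman-2-yl]phenoxy}chroman-4-one | O=C1C[C@@H](c2ccc(Oc3c(OCc4ccccc4)cc4c(c3OCc3ccccc3)C(=O)C[C@@H](c3ccc(OCc5ccccc5)cc3)O4)cc2)Oc2cc(OCc3ccccc3)cc(OCc3ccccc3)c21 | intermediate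
18 | (2S)-6-{4-[(2S)-5,7-dihydroxy-4-oxochroman-2-yl]phenoxy}-5,7-dihydroxy-2-(4-hydroxyphenyl)chroman-4-one | O=C1C[C@@H](c2ccc(Oc3c(O)cc4c(c3O)C(=O)C[C@@H](c3ccc(O)cc3)O4)cc2)Oc2cc(O)cc(O)c21 | target

## Step count and least certain steps

Total step count: 11. Longest linear sequence: 11 steps (1 to 18); 5, 9 and 13 enter as purchased building blocks.

**Step 8 (key step).** The most likely failure is ionisation of the benzylic, propargylic C2–O bond by the Lewis acid or by traces of strong acid from the catalyst. That would erode the configuration at C2 of unit 1 or transfer the propargyl group to ring carbon. The second danger is acid-triggered oligomerisation of the very electron-rich chromene once formed. The fallback sets out from 14 and closes the same C4–C4a bond by acylation instead of hydroarylation. Anti-Markovnikov hydration of the terminal alkyne (CpRu(MeCN)3PF6 with 5,5'-bis(trifluoromethyl)-2,2'-bipyridine, aqueous N-methylpyrrolidinone, rt) should give (3S)-3-[3,5-bis(benzyloxy)phenoxy]-3-(4-{[(2S)-5,7-bis(benzyloxy)-2-[4-(benzyloxy)phenyl]-4-oxochroman-6-yl]oxy}phenyl)propanal F1. This is oxidised at once (NaClO2, NaH2PO4, 2-methyl-2-butene, t-BuOH/H2O) to the corresponding propanoic acid F2. Trifluoroacetic anhydride in CH2Cl2 at 0 °C then brings about intramolecular Friedel–Crafts acylation of ring A. This fallback comes back to the route at 17 and bypasses 15 and 16.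

**Step 7.** The phloroglucinol-type phenol 13 may be captured through a ring carbon instead of oxygen, since copper allenylidenes are known to alkylate electron-rich phenols at carbon, or facial selectivity may be modest with this bulky nucleophile. The fallback sets out from 10. Enantioselective alkynylation (Me2Zn, trimethylsilylacetylene, the ProPhenol ligand antipode that gives the required carbinol, toluene, 0 °C) should give (2S)-5,7-bis(benzyloxy)-2-[4-(benzyloxy)phenyl]-6-{4-[(1S)-1-hydroxy-3-(trimethylsilyl)prop-2-yn-1-yl]phenoxy}chroman-4-one F3. Buffered desilylation (Bu4NF, AcOH, THF, 0 °C) gives (2S)-5,7-bis(benzyloxy)-2-[4-(benzyloxy)phenyl]-6-{4-[(1R)-1-hydroxyprop-2-yn-1-yl]phenoxy}chroman-4-one F4. A Mitsunobu reaction with 13 (PPh3, diisopropyl azodicarboxylate, toluene, 0 °C) then inverts the carbinol and comes back to the route at 14. Partial ionisation at this benzylic, propargylic centre can cost enantiopurity, which is why the Mitsunobu reaction is the fallback and not the main route.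

**Step 5.** Insertion into the electron-rich, 5-substituted chromone may be slow, so that protodeboronation of 9 outruns it; arylation of the formyl group or incomplete facial control are further risks. The fallback sets out from 8. The aldehyde is masked (ethylene glycol, TsOH, toluene, water separator) as 5,7-bis(benzyloxy)-6-[4-(1,3-dioxolan-2-yl)phenoxy]-4H-chromen-4-one F5. A 1,4-addition of 9 under monovalent rhodium ([RhOH(cod)]2 with an electron-poor atropisomeric bisphosphine of the MeO-BIPHEP type, toluene/H2O) should give (2S)-5,7-bis(benzyloxy)-2-[4-(benzyloxy)phenyl]-6-[4-(1,3-dioxolan-2-yl)phenoxy]chroman-4-one F6. Mild aqueous acid (HCl, THF/H2O, rt) removes the acetal and comes back to the route at 10.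

**Step 9.** The electron-rich chromene or the flavan-4-ol may degrade under the oxidising medium (loss of water from 16, cationic oligomers), or the benzylic radical may be reduced before it meets oxygen. The fallback sets out from 15. Rhodium-catalysed hydroboration with catecholborane ([Rh(cod)2]BF4, 1,4-bis(diphenylphosphino)butane, THF, −20 °C) places boron at the benzylic carbon and tolerates ketones. It should give the C4 benzodioxaborolyl derivative of the chroman, (2S)-6-{4-[(2S)-4-(1,3,2-benzodioxaborol-2-yl)-5,7-bis(benzyloxy)chroman-2-yl]phenoxy}-5,7-bis(benzyloxy)-2-[4-(benzyloxy)phenyl]chroman-4-one F7. Oxidation (NaBO3·4H2O, THF/H2O) then comes back to the route at 16.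

**Step 2.** The hydroquinone product is more easily oxidised than the starting phenol, and the lipophilic dibenzyl ether dissolves poorly in aqueous base, so conversion may be low and over-oxidation significant. The fallback sets out from 2. Teuber oxidation with potassium nitrosodisulfonate ((KSO3)2NO, KH2PO4, acetone/H2O) should give 2-acetyl-3,5-bis(benzyloxy)-1,4-benzoquinone F8. Reduction with Na2S2O4 (EtOAc/H2O) then comes back to the route at 4.

## Further compounds

F1 | step 8 | (3S)-3-[3,5-bis(benzyloxy)phenoxy]-3-(4-{[(2S)-5,7-bis(benzyloxy)-2-[4-(benzyloxy)phenyl]-4-oxochroman-6-yl]oxy}phenyl)propanal | O=CC[C@@H](c1ccc(Oc2c(OCc3ccccc3)cc3c(c2OCc2ccccc2)C(=O)C[C@@H](c2ccc(OCc4ccccc4)cc2)O3)cc1)Oc1cc(OCc2ccccc2)cc(OCc2ccccc2)c1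
F2 | step 8 | (3S)-3-[3,5-bis(benzyloxy)phenoxy]-3-(4-{[(2S)-5,7-bis(benzyloxy)-2-[4-(benzyloxy)phenyl]-4-oxochroman-6-yl]oxy}phenyl)propanoic acid | OC(=O)C[C@@H](c1ccc(Oc2c(OCc3ccccc3)cc3c(c2OCc2ccccc2)C(=O)C[C@@H](c2ccc(OCc4ccccc4)cc2)O3)cc1)Oc1cc(OCc2ccccc2)cc(OCc2ccccc2)c1
F3 | step 7 | (2S)-5,7-bis(benzyloxy)-2-[4-(benzyloxy)phenyl]-6-{4-[(1S)-1-hydroxy-3-(trimethylsilyl)prop-2-yn-1-yl]phenoxy}chroman-4-one | C[Si](C)(C)C#C[C@H](c1ccc(Oc2c(OCc3ccccc3)cc3c(c2OCc2ccccc2)C(=O)C[C@@H](c2ccc(OCc4ccccc4)cc2)O3)cc1)O
F4 | step 7 | (2S)-5,7-bis(benzyloxy)-2-[4-(benzyloxy)phenyl]-6-{4-[(1R)-1-hydroxyprop-2-yn-1-yl]phenoxy}chroman-4-one | C#C[C@H](c1ccc(Oc2c(OCc3ccccc3)cc3c(c2OCc2ccccc2)C(=O)C[C@@H](c2ccc(OCc4ccccc4)cc2)O3)cc1)O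
F5 | step 5 | 5,7-bis(benzyloxy)-6-[4-(1,3-dioxolan-2-yl)phenoxy]-4H-chromen-4-one | C1COC(O1)c1ccc(Oc2c(OCc3ccccc3)cc3occc(=O)c3c2OCc2ccccc2)cc1
F6 | step 5 | (2S)-5,7-bis(benzyloxy)-2-[4-(benzyloxy)phenyl]-6-[4-(1,3-dioxolan-2-yl)phenoxy]chroman-4-one | C1COC(O1)c1ccc(Oc2c(OCc3ccccc3)cc3c(c2OCc2ccccc2)C(=O)C[C@@H](c2ccc(OCc4ccccc4)cc2)O3)cc1
F7 | step 9 | (2S)-6-{4-[(2S)-4-(1,3,2-benzodioxaborol-2-yl)-5,7-bis(benzyloxy)chroman-2-yl]phenoxy}-5,7-bis(benzyloxy)-2-[4-(benzyloxy)phenyl]chroman-4-one, both C4 epimers | c1ccc2OB(Oc2c1)C1C[C@@H](c2ccc(Oc3c(OCc4ccccc4)cc4c(c3OCc3ccccc3)C(=O)C[C@@H](c3ccc(OCc5ccccc5)cc3)O4)cc2)Oc2cc(OCc3ccccc3)cc(OCc3ccccc3)c21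
F8 | step 2 | 2-acetyl-3,5-bis(benzyloxy)-1,4-benzoquinone | CC(=O)C1=C(OCc2ccccc2)C(=O)C(OCc2ccccc2)=CC1=O
A1 | alternative 1 | 3-(4-bromophenoxy)-4-ethoxy-5-[1-(tert-butyldimethylsilyloxy)ethyl]-6-(triisopropylsilyloxy)-2-(trimethylsilyl)phenol | CC(O[Si](C)(C)C(C)(C)C)c1c(O[Si](C(C)C)(C(C)C)C(C)C)c([Si](C)(C)C)c(O)c(Oc2ccc(Br)cc2)c1OCC
A2 | alternative 1 | 4-(4-bromophenoxy)-3-ethoxy-2-[1-(tert-butyldimethylsilyloxy)ethyl]cyclobut-2-en-1-one | O=C1C(C(C)O[Si](C)(C)C(C)(C)C)=C(OCC)C1Oc1ccc(Br)cc1
A3 | alternative 1 | trimethyl{[tri(propan-2-yl)silyl]oxyethynyl}silane | C[Si](C)(C)C#CO[Si](C(C)C)(C(C)C)C(C)C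
A4 | alternative 2 | (2S)-6-(4-bromophenoxy)-5,7-dihydroxy-2-[4-(methoxymethoxy)phenyl]chroman-4-one | O=C1C[C@@H](c2ccc(OCOC)cc2)Oc2cc(O)c(Oc3ccc(Br)cc3)c(O)c21
A5 | alternative 2 | 5-(4-bromophenoxy)-6-({(2S)-2-[4-(methoxymethoxy)phenyl]-4-oxo-3,4-dihydro-2H-pyran-6-yl}methyl)-2,2-dimethyl-4H-1,3-dioxin-4-one | CC1(C)OC(=O)C(Oc2ccc(Br)cc2)=C(CC2=CC(=O)C[C@@H](c3ccc(OCOC)cc3)O2)O1
A6 | alternative 3 | (2S)-5,7-bis(benzyloxy)-2-[4-(benzyloxy)phenyl]-6-(4-bromophenoxy)chroman-4-one | O=C1C[C@@H](c2ccc(OCc3ccccc3)cc2)Oc2cc(OCc3ccccc3)c(Oc3ccc(Br)cc3)c(OCc3ccccc3)c21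
A7 | alternative 3 | tert-butyl{[1-(2,4-bis(benzyloxy)-6-{[4-(benzyloxy)phenyl](methoxy)methoxy}-3-(4-bromophenoxy)phenyl)ethenyl]oxy}dimethylsilane, racemic at the acetal carbon | C=C(O[Si](C)(C)C(C)(C)C)c1c(OC(OC)c2ccc(OCc3ccccc3)cc2)cc(OCc2ccccc2)c(Oc2ccc(Br)cc2)c1OCc1ccccc1
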